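The constants of this scheme weigh unequally on the share of target.

    reagent ⇌ dormant form (K1 = 2.0, k1 = 0.028 s⁻¹)
    substrate + target → side product (k2 = 2.5 L mol⁻¹ s⁻¹)
    intermediate → target (k3 = 0.0088 s⁻¹)
    reagent + target → over-reaction product (k4 = 0.040 L mol⁻¹ s⁻¹)
    substrate + reagent → intermediate (k5 = 4.9 L mol⁻¹ s⁻¹)

| flask | substrate | reagent | remark | time |
|---|---|---|---|---|
| dawn | 0.020 M | 0.0200 M | one stirred flow tank at steady state, fed with the mixture as stated, mean residence time 1.5 min |  |
| autumn | 0.020 M | 0.0200 M | everything together in a closed stirred flask, run for 1.5 min | 1.5 min |
| dusk | 0.020 M (fed, over 1.20 min) | 0.0200 M | all but substrate at the start; substrate goes in evenly over 1.20 min, the run ends at 1.5 min | 1.5 min |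
| winter | 0.020 M | 0.0200 M (fed, over 1.20 min) | a stirred flask in which reagent is dosed at a steady rate over 1.20 min without added volume, worked up at 1.5 min | 1.5 min |

* the set-up with the highest share of target in all that became target or side product or over-reaction product, at the outlet or at the end ("none" if the first two lie within 2 percentage points) (dawn / autumn / dusk / winter / none)
* share of target in all that became target or side product or over-reaction product, at the outlet or at the end, dawn
* share of target in all that became target or side product or over-reaction product, at the outlet or at the end, autumn
* share of target in all that became target or side product or over-reaction product, at the outlet or at the end, dusk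
* share of target in all that became target or side product or over-reaction product, at the outlet or at the end, winter

- percentages count the substrate that a species holds: one side product counts as two
- the stated concentrations are those of everything mixed, before any reaction; amounts are the same in each set-up
- the feed brings no volume worth counting
- run time (autumn): 1.5 min

The over-reaction constant can be off with little harm. With reagent held as charged in autumn, target's half-life by that step is 14 min, longer than the run of 1.5 min and longer than the 0.23 min by the side-product step on the same footing. The intermediate's constant matters more: its half-life of 1.3 min is longer than the 0.12 min of substrate by the reagent step in autumn, so target arrives late. The drift constants enter through the reagent balance. Charged reagent is free, dormant or spent, and at equilibrium the dormant form holds 66.7 % of what is unspent. Forward drift has a half-life of 0.41 min, longer than substrate's, so in autumn reagent goes first to substrate.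

The constants to know well are those of substrate's two consumers, 4.9 L mol⁻¹ s⁻¹ for reagent and 2.5 L mol⁻¹ s⁻¹ for target, since an error in either shifts the split directly. Their quotient is 1.96. This crossover ratio, a selectivity factor, is the target-to-reagent ratio at which substrate goes equally to intermediate and to side product. With equal charges it reads directly on fractions of the charge. Dusk and winter stretch the reagent step over 1.20 min, longer than substrate's half-life, so this reckoning puts autumn first and stops short of percentages.

The forecast names autumn, with 26.7 % for dawn, 49.5 % for autumn, 40 % for dusk and 41 % for winter, holding that “the set-up that uses up substrate earliest while target is still scarce does best”.

The simulation gives autumn first at 48.3 %, then winter at 43.4 %, dusk at 40.1 % and dawn at 26.8 %.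

At 1.50 min winter holds target at 13.4 % of the substrate charge and reagent at 11.2 % of its own, a ratio of 1.19, below the crossover, so side product is forming at 0.607 of the pace of intermediate. The winter flask with reagent cut to 0.0050 M ends with target at 2.56 % and reagent at 3.96 % of that smaller charge. Its ratio is 2.59, above the crossover, side product forms at 1.32 of that pace, and its share of target ends at 25.1 %.

All constants are made up; the rest is arithmetic.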